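**Retrosynthetic overview**

Numbering: ring A is C1(OAc)–C2–C3–C8–C9=C10(Me), ring B is C3–C4(Me)–C5(OAc)–C6–C7–C8, and the exocyclic alkene is C7=C11 with methyl C12 and oxygenated C13.
The route rests on the homoallylic array O–C5–C6–C7=C11 of ring B: it is cut at C5–C6 by an intramolecular type 2 carbonyl-ene reaction of aldehyde 22, in which the hydrogen of the stereogenic C11 is transferred and the C11 configuration becomes the E geometry of C7=C11 (ring B is formed last).
End game: axial C5 alcohol 23, then ketone, equatorial alcohol, diacetate, desilylation and C13 formate.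
Aldehyde 22 comes from Diels–Alder adduct 15 (ring A, formed first from dienyl acetate 13 and methyl vinyl ketone); C4 is set by equilibration in the cis-fused lactol 18, and the C7 carbinol is then turned into the 1,1-disubstituted alkene.
Diene 13 comes from methyl (S)-3-hydroxy-2-methylpropanoate (C7, C11 to C13) by Brown allylation, ozonolysis, Wittig olefination and dienol acetate formation.

Key step: step 15

Remark: the C13 oxygen is carried as its tert-butyldiphenylsilyl ether so that it survives the acidic steps 10 and 11; (−)-B-allyldiisopinocampheylborane and the (R)-diphenylprolinol-derived oxazaborolidine are assumed to be commercial.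

**Route**

Step 1
Reactants: 1 methyl (S)-3-hydroxy-2-methylpropanoate
Product: 2 methyl (S)-3-[(tert-butyldiphenylsilyl)oxy]-2-methylpropanoate
Conditions: TBDPSCl, imidazole, DMF, rt
Reagents that add atoms: tert-butyl(chloro)diphenylsilane, CC(C)(C)[Si](Cl)(c1ccccc1)c1ccccc1
Why: Imidazole-promoted silylation of the primary alcohol leaves the C11 stereocentre untouched and gives an ether that withstands the later acidic steps.

Step 2
Reactants: 2 methyl (S)-3-[(tert-butyldiphenylsilyl)oxy]-2-methylpropanoate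
Product: 3 (S)-3-[(tert-butyldiphenylsilyl)oxy]-2-methylpropanal
Conditions: i-Bu2AlH, CH2Cl2, −78 °C; aqueous potassium sodium tartrate
Reagents that add atoms: none
Why: Partial reduction of the ester with i-Bu2AlH at low temperature stops at the aluminium hemiacetal, which releases the configurationally labile aldehyde only on work-up, and the aldehyde is used at once.

Step 3
Reactants: 3 (S)-3-[(tert-butyldiphenylsilyl)oxy]-2-methylpropanal; 4 (−)-B-allyldiisopinocampheylborane
Product: 6 (2S,3S)-1-[(tert-butyldiphenylsilyl)oxy]-2-methylhex-5-en-3-ol, via diisopinocampheylborinate ester 5 (not isolated)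
Conditions: Et2O, −78 °C; then NaOH, H2O2, H2O, 0 °C → rt
Reagents that add atoms: (−)-B-allyldiisopinocampheylborane 4, C=CCB([C@@H]1C[C@@H]2C[C@H]([C@H]1C)C2(C)C)[C@@H]1C[C@@H]2C[C@H]([C@H]1C)C2(C)C
Why: Brown allylation under reagent control: the allylborane derived from (+)-α-pinene should add to the Si face of the aldehyde through a six-membered chair transition state and set C7 as S (2,3-syn), a temporary centre that steers the Diels–Alder face in step 8 and anchors the lactol in step 10, after which oxidative work-up cleaves the borinate.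

Step 4
Reactants: 6 (2S,3S)-1-[(tert-butyldiphenylsilyl)oxy]-2-methylhex-5-en-3-ol
Product: 7 (2S,3S)-1-[(tert-butyldiphenylsilyl)oxy]-2-methyl-3-[(triethylsilyl)oxy]hex-5-ene
Conditions: TESCl, imidazole, CH2Cl2, 0 °C → rt
Reagents that add atoms: chlorotriethylsilane, CC[Si](Cl)(CC)CC
Why: Silylation of the secondary alcohol protects the C7 oxygen with a group that is a poor leaving group during dienolate formation and can be removed by mild acid beside the tert-butyldiphenylsilyl ether.

Step 5
Reactants: 7 (2S,3S)-1-[(tert-butyldiphenylsilyl)oxy]-2-methyl-3-[(triethylsilyl)oxy]hex-5-ene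
Product: 9 (3S,4S)-5-[(tert-butyldiphenylsilyl)oxy]-4-methyl-3-[(triethylsilyl)oxy]pentanal, via secondary ozonide 8 (not isolated)
Conditions: O3, CH2Cl2, −78 °C; then PPh3, −78 °C → rt
Reagents that add atoms: ozone, [O-][O+]=O
Why: Ozonolysis of the only alkene and reduction of the ozonide with PPh3 shortens the chain by one carbon to the β-silyloxy aldehyde, which is used without chromatography to avoid β-elimination.

Step 6
Reactants: 9 (3S,4S)-5-[(tert-butyldiphenylsilyl)oxy]-4-methyl-3-[(triethylsilyl)oxy]pentanal; 10 2-(triphenylphosphoranylidene)propanal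
Product: 11 (2E,5S,6S)-7-[(tert-butyldiphenylsilyl)oxy]-2,6-dimethyl-5-[(triethylsilyl)oxy]hept-2-enal
Conditions: toluene, 80 °C
Reagents that add atoms: 2-(triphenylphosphoranylidene)propanal 10, CC(C=O)=P(c1ccccc1)(c1ccccc1)c1ccccc1
Why: Wittig olefination with the stabilised, α-branched ylide should give the (E)-trisubstituted enal and brings in C1, C10 and the C10 methyl.

Step 7
Reactants: 11 (2E,5S,6S)-7-[(tert-butyldiphenylsilyl)oxy]-2,6-dimethyl-5-[(triethylsilyl)oxy]hept-2-enal
Product: 13 (1E,3E,5S,6S)-7-[(tert-butyldiphenylsilyl)oxy]-2,6-dimethyl-5-[(triethylsilyl)oxy]hepta-1,3-dien-1-yl acetate, via potassium dienolate 12 (not isolated)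
Conditions: KN(SiMe3)2, THF, −78 °C; then Ac2O, −78 °C
Reagents that add atoms: acetic anhydride, CC(=O)OC(C)=O
Why: γ-Deprotonation of the s-trans enal at C8 gives the extended potassium dienolate, and O-acetylation should give the (1E,3E)-dienyl acetate, since the oxygen stays trans to C9 and the new C8=C9 bond avoids allylic strain with the C10 methyl.

Step 8
Reactants: 13 (1E,3E,5S,6S)-7-[(tert-butyldiphenylsilyl)oxy]-2,6-dimethyl-5-[(triethylsilyl)oxy]hepta-1,3-dien-1-yl acetate; 14 methyl vinyl ketone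
Product: 15 (1R,4R,5S)-5-acetyl-4-{(1S,2S)-3-[(tert-butyldiphenylsilyl)oxy]-2-methyl-1-[(triethylsilyl)oxy]propyl}-2-methylcyclohex-2-en-1-yl acetate (C1 acetate, C3 acetyl and C8 side chain all cis)
Conditions: (R)-3,3-diphenyl-1-(o-tolyl)tetrahydro-1H,3H-pyrrolo[1,2-c][1,3,2]oxazaborole (20 mol%), HN(SO2CF3)2 (20 mol%), CH2Cl2, −78 → −40 °C
Reagents that add atoms: methyl vinyl ketone 14, CC(=O)C=C
Why: Lewis-acid-catalysed endo Diels–Alder reaction that closes ring A: the C10 methyl ("para") and the C8 alkyl group ("ortho") both direct the acetyl-bearing carbon C3 to C8 and should outweigh the weakly donating acetoxy group, the endo transition state of the (1E,3E)-diene places the C1 acetate, the C3 acetyl and the C8 side chain all cis, and the absolute sense comes from the protonated oxazaborolidine, which by the α-C–H···O model should leave the Re face at C3 of the bound enone open, reinforced by the S-configured C7 centre, whose C11 branch lies anti to the incoming dienophile with the silyloxy group inside.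

Step 9
Reactants: 15 (1R,4R,5S)-5-acetyl-4-{(1S,2S)-3-[(tert-butyldiphenylsilyl)oxy]-2-methyl-1-[(triethylsilyl)oxy]propyl}-2-methylcyclohex-2-en-1-yl acetate
Product: 16 (1R,4R,5S)-4-{(1S,2S)-3-[(tert-butyldiphenylsilyl)oxy]-2-methyl-1-[(triethylsilyl)oxy]propyl}-5-(1-methoxyprop-1-en-2-yl)-2-methylcyclohex-2-en-1-yl acetate (E/Z mixture at the enol ether)
Conditions: MeOCH2PPh3Cl, KN(SiMe3)2, THF, −78 → 0 °C
Reagents that add atoms: (methoxymethyl)triphenylphosphonium chloride, [Cl-].COC[P+](c1ccccc1)(c1ccccc1)c1ccccc1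
Why: Wittig methoxymethylenation of the methyl ketone adds C5 at the aldehyde oxidation level; a slight excess of ylide at low temperature should leave the acetate and the epimerisable C3 centre untouched, and the E/Z mixture is of no consequence.

Step 10
Reactants: 16 (1R,4R,5S)-4-{(1S,2S)-3-[(tert-butyldiphenylsilyl)oxy]-2-methyl-1-[(triethylsilyl)oxy]propyl}-5-(1-methoxyprop-1-en-2-yl)-2-methylcyclohex-2-en-1-yl acetate
Product: 18 (1S,4R,4aS,6R,8aS)-1-{(2S)-1-[(tert-butyldiphenylsilyl)oxy]propan-2-yl}-3-hydroxy-4,7-dimethyl-3,4,4a,5,6,8a-hexahydro-1H-isochromen-6-yl acetate (cis-fused lactol, anomer mixture), via hydroxy aldehyde 17 (not isolated)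
Conditions: TsOH·H2O (catalytic), THF/H2O, rt; then DBU (catalytic), CH2Cl2, rt
Reagents that add atoms: water, O
Why: Acid hydrolyses the enol ether and the triethylsilyl ether, the hydroxy aldehyde closes to the six-membered lactol, and base equilibration through the open aldehyde sets C4 under thermodynamic control, because in the cis-fused lactol only the chair with C9 axial keeps C2 and the C7 side chain equatorial, and in that chair the methyl is equatorial in the wanted C4 epimer but syn-axial to C9 in the other.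

Step 11
Reactants: 18 cis-fused lactol
Product: 19 (1R,4S,5S)-4-{(1S,2S)-3-[(tert-butyldiphenylsilyl)oxy]-1-hydroxy-2-methylpropyl}-5-[(1R)-1-(1,3-dithian-2-yl)ethyl]-2-methylcyclohex-2-en-1-yl acetate
Conditions: HS(CH2)3SH, BF3·OEt2, CH2Cl2, −40 °C
Reagents that add atoms: propane-1,3-dithiol, SCCCS
Why: Lewis-acid-mediated dithioacetalisation opens the lactol to the 1,3-dithiane and frees the C7 hydroxyl, and since C4 is no longer next to a carbonyl group it keeps the configuration set in step 10.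

Step 12
Reactants: 19 hydroxy dithiane
Product: 20 (1R,4S,5S)-4-{(2S)-3-[(tert-butyldiphenylsilyl)oxy]-2-methylpropanoyl}-5-[(1R)-1-(1,3-dithian-2-yl)ethyl]-2-methylcyclohex-2-en-1-yl acetate
Conditions: Dess–Martin periodinane, NaHCO3, CH2Cl2, 0 °C → rt
Reagents that add atoms: none
Why: Dess–Martin oxidation under buffered, non-basic conditions should give the ketone without epimerisation at C8 or C11 and without attack on the dithiane, which tolerates the anhydrous reagent.

Step 13
Reactants: 20 keto dithiane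
Product: 21 (1R,4S,5S)-4-{(3R)-4-[(tert-butyldiphenylsilyl)oxy]-3-methylbut-1-en-2-yl}-5-[(1R)-1-(1,3-dithian-2-yl)ethyl]-2-methylcyclohex-2-en-1-yl acetate
Conditions: Zn, CH2Br2, TiCl4, THF/CH2Cl2, 0 °C → rt
Reagents that add atoms: dibromomethane, BrCBr
Why: Takai–Lombardo methylenation with the titanium methylidene made from CH2Br2, Zn and TiCl4 is non-basic, spares acetate and dithiane and is suited to hindered, enolisable ketones, so that C6 is added while C8 and C11 keep their configuration.

Step 14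
Reactants: 21 methylene dithiane
Product: 22 (1R,4S,5S)-4-{(3R)-4-[(tert-butyldiphenylsilyl)oxy]-3-methylbut-1-en-2-yl}-2-methyl-5-[(2R)-1-oxopropan-2-yl]cyclohex-2-en-1-yl acetate
Conditions: MeI, CaCO3, MeCN/H2O, 40 °C
Reagents that add atoms: water, O
Why: S-Methylation turns the dithiane into a leaving group and buffered hydrolysis releases the aldehyde under near-neutral conditions that should neither epimerise C4 nor touch the three alkenes.

Step 15
Reactants: 22 (1R,4S,5S)-4-{(3R)-4-[(tert-butyldiphenylsilyl)oxy]-3-methylbut-1-en-2-yl}-2-methyl-5-[(2R)-1-oxopropan-2-yl]cyclohex-2-en-1-yl acetate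
Product: 23 (3S,4R,4aS,6R,8aS)-1-{(E)-1-[(tert-butyldiphenylsilyl)oxy]propan-2-ylidene}-3-hydroxy-4,7-dimethyl-1,2,3,4,4a,5,6,8a-octahydronaphthalen-6-yl acetate (C5 hydroxyl axial, cis to the C4 methyl)
Conditions: Me2AlCl (2.5 equiv), CH2Cl2, −78 → −20 °C
Reagents that add atoms: none
Why: Me2AlCl binds the aldehyde oxygen and the activated carbonyl carbon C5 bonds to the methylene carbon C6 while the C11 hydrogen passes to oxygen on the same face of the C6=C7–C11 unit, a six-centre carbonyl-ene process after which the alcohol–aluminium complex loses methane so that no acid is left to isomerise the product. The closest known reaction is the Me2AlCl-promoted type 2 intramolecular carbonyl-ene cyclisation of 5-alkylhex-5-enals to 3-alkylidenecyclohexanols. Ring B closes in a 6-endo-trig mode at the alkene (C6 and C7 both inside the ring, the carbonyl oxygen outside) through a chair in which C2 and the C4 methyl are equatorial and C9 is axial at C8, whereas the flipped chair would set the aluminium-bearing oxygen syn-axial to C2 and the C4 methyl axial. The new C5 stereocentre is fixed by that chair, because only an axial C5–O bond reaches the C11 hydrogen, so the hydroxyl should come out axial and cis to the C4 methyl. The step needs one alkene face and one C11 rotamer: the chair fixes the face, and on that face the R-configured C11 can present its hydrogen only with C13 towards C6 and C12 towards C8, which is the E alkene. The C8 hydrogen lies in the plane of the alkene and C9 sits on the far face, so C8 cannot act as hydrogen donor, and the ring A alkene is deactivated by its allylic acetate and would need a strained bicyclo[3.2.1] closure.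

Step 16
Reactants: 23 axial homoallylic alcohol
Product: 24 (4R,4aS,6R,8aS)-1-{(E)-1-[(tert-butyldiphenylsilyl)oxy]propan-2-ylidene}-4,7-dimethyl-3-oxo-1,2,3,4,4a,5,6,8a-octahydronaphthalen-6-yl acetate
Conditions: Dess–Martin periodinane, NaHCO3, CH2Cl2, 0 °C
Reagents that add atoms: none
Why: Dess–Martin oxidation of the axial alcohol gives the β,γ-unsaturated ketone without moving the exocyclic alkene into conjugation, and the equatorial C4 methyl is also the thermodynamic epimer next to the new carbonyl group.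

Step 17
Reactants: 24 ring B ketone
Product: 25 (3R,4R,4aS,6R,8aS)-1-{(E)-1-[(tert-butyldiphenylsilyl)oxy]propan-2-ylidene}-3-hydroxy-4,7-dimethyl-1,2,3,4,4a,5,6,8a-octahydronaphthalen-6-yl acetate (C5 hydroxyl equatorial, trans to the C4 methyl)
Conditions: NaBH4, CeCl3·7H2O, MeOH, −78 °C
Reagents that add atoms: none
Why: Luche reduction: axial hydride delivery to the face of C5 that carries only the axial C3 hydrogen should give the equatorial alcohol trans to the C4 methyl, and acetate and alkenes are inert at low temperature.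

Step 18
Reactants: 25 equatorial alcohol
Product: 26 (3R,4R,4aS,6R,8aS)-1-{(E)-1-[(tert-butyldiphenylsilyl)oxy]propan-2-ylidene}-4,7-dimethyl-1,2,3,4,4a,5,6,8a-octahydronaphthalene-3,6-diyl diacetate
Conditions: Ac2O, pyridine, DMAP, CH2Cl2, rt
Reagents that add atoms: acetic anhydride, CC(=O)OC(C)=O
Why: DMAP-catalysed acylation of the equatorial secondary alcohol gives the second acetate with no change at any stereocentre.

Step 19
Reactants: 26 silyl ether diacetate
Product: 27 (3R,4R,4aS,6R,8aS)-1-[(E)-1-hydroxypropan-2-ylidene]-4,7-dimethyl-1,2,3,4,4a,5,6,8a-octahydronaphthalene-3,6-diyl diacetate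
Conditions: HF·pyridine, pyridine, THF, 0 °C → rt
Reagents that add atoms: none
Why: Fluoride cleaves the silyl ether under buffered conditions that leave both acetates and the tetrasubstituted allylic system untouched.

Step 20
Reactants: 27 allylic alcohol diacetate
Product: 28 (2E)-2-[(3R,4R,4aS,6R,8aS)-3,6-diacetoxy-4,7-dimethyl-3,4,4a,5,6,8a-hexahydronaphthalen-1(2H)-ylidene]propyl formate (target)
Conditions: acetic formic anhydride, pyridine, CH2Cl2, 0 °C
Reagents that add atoms: acetic formic anhydride, CC(=O)OC=O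
Why: The mixed anhydride transfers its formyl group selectively to the primary allylic alcohol, which gives the formate and completes the target.

**Compound list**

1 | methyl (S)-3-hydroxy-2-methylpropanoate | COC(=O)[C@@H](C)CO | starting material
2 | methyl (S)-3-[(tert-butyldiphenylsilyl)oxy]-2-methylpropanoate | COC(=O)[C@@H](C)CO[Si](c1ccccc1)(c1ccccc1)C(C)(C)C | intermediate
3 | (S)-3-[(tert-butyldiphenylsilyl)oxy]-2-methylpropanal | O=C[C@@H](C)CO[Si](c1ccccc1)(c1ccccc1)C(C)(C)C | intermediate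
4 | (−)-B-allyldiisopinocampheylborane | C=CCB([C@@H]1C[C@@H]2C[C@H]([C@H]1C)C2(C)C)[C@@H]1C[C@@H]2C[C@H]([C@H]1C)C2(C)C | starting material
5 | diisopinocampheylborinate ester of 6 (formed in the flask) | C=CC[C@H](OB([C@@H]1C[C@@H]2C[C@H]([C@H]1C)C2(C)C)[C@@H]1C[C@@H]2C[C@H]([C@H]1C)C2(C)C)[C@@H](C)CO[Si](c1ccccc1)(c1ccccc1)C(C)(C)C | intermediate
6 | (2S,3S)-1-[(tert-butyldiphenylsilyl)oxy]-2-methylhex-5-en-3-ol | C=CC[C@H](O)[C@@H](C)CO[Si](c1ccccc1)(c1ccccc1)C(C)(C)C | intermediate
7 | (2S,3S)-1-[(tert-butyldiphenylsilyl)oxy]-2-methyl-3-[(triethylsilyl)oxy]hex-5-ene | C=CC[C@H](O[Si](CC)(CC)CC)[C@@H](C)CO[Si](c1ccccc1)(c1ccccc1)C(C)(C)C | intermediate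
8 | secondary ozonide (1,2,4-trioxolane) of 7 (formed in the flask) | C1(C[C@H](O[Si](CC)(CC)CC)[C@@H](C)CO[Si](c2ccccc2)(c2ccccc2)C(C)(C)C)OCOO1 | intermediate
9 | (3S,4S)-5-[(tert-butyldiphenylsilyl)oxy]-4-methyl-3-[(triethylsilyl)oxy]pentanal | O=CC[C@H](O[Si](CC)(CC)CC)[C@@H](C)CO[Si](c1ccccc1)(c1ccccc1)C(C)(C)C | intermediate
10 | 2-(triphenylphosphoranylidene)propanal | CC(C=O)=P(c1ccccc1)(c1ccccc1)c1ccccc1 | starting material
11 | (2E,5S,6S)-7-[(tert-butyldiphenylsilyl)oxy]-2,6-dimethyl-5-[(triethylsilyl)oxy]hept-2-enal | O=C/C(C)=C/C[C@H](O[Si](CC)(CC)CC)[C@@H](C)CO[Si](c1ccccc1)(c1ccccc1)C(C)(C)C | intermediate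
12 | potassium (1E,3E)-dienolate of 11 (formed in the flask) | [K+].[O-]/C=C(C)/C=C/[C@H](O[Si](CC)(CC)CC)[C@@H](C)CO[Si](c1ccccc1)(c1ccccc1)C(C)(C)C | intermediate
13 | (1E,3E,5S,6S)-7-[(tert-butyldiphenylsilyl)oxy]-2,6-dimethyl-5-[(triethylsilyl)oxy]hepta-1,3-dien-1-yl acetate | CC(=O)O/C=C(C)/C=C/[C@H](O[Si](CC)(CC)CC)[C@@H](C)CO[Si](c1ccccc1)(c1ccccc1)C(C)(C)C | intermediate
14 | methyl vinyl ketone (but-3-en-2-one) | CC(=O)C=C | starting material
15 | (1R,4R,5S)-5-acetyl-4-{(1S,2S)-3-[(tert-butyldiphenylsilyl)oxy]-2-methyl-1-[(triethylsilyl)oxy]propyl}-2-methylcyclohex-2-en-1-yl acetate | CC(=O)O[C@@H]1C[C@H](C(C)=O)[C@H]([C@H](O[Si](CC)(CC)CC)[C@@H](C)CO[Si](c2ccccc2)(c2ccccc2)C(C)(C)C)C=C1C | intermediate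
16 | (1R,4R,5S)-4-{(1S,2S)-3-[(tert-butyldiphenylsilyl)oxy]-2-methyl-1-[(triethylsilyl)oxy]propyl}-5-(1-methoxyprop-1-en-2-yl)-2-methylcyclohex-2-en-1-yl acetate (E/Z mixture) | CC(=O)O[C@@H]1C[C@H](C(C)=COC)[C@H]([C@H](O[Si](CC)(CC)CC)[C@@H](C)CO[Si](c2ccccc2)(c2ccccc2)C(C)(C)C)C=C1C | intermediate
17 | hydroxy aldehyde, both C4 epimers (formed in the flask) | CC(=O)O[C@@H]1C[C@H](C(C)C=O)[C@H]([C@H](O)[C@@H](C)CO[Si](c2ccccc2)(c2ccccc2)C(C)(C)C)C=C1C | intermediate
18 | (1S,4R,4aS,6R,8aS)-1-{(2S)-1-[(tert-butyldiphenylsilyl)oxy]propan-2-yl}-3-hydroxy-4,7-dimethyl-3,4,4a,5,6,8a-hexahydro-1H-isochromen-6-yl acetate (anomer mixture) | CC(=O)O[C@@H]1C[C@@H]2[C@@H](C)C(O)O[C@H]([C@@H](C)CO[Si](c3ccccc3)(c3ccccc3)C(C)(C)C)[C@@H]2C=C1C | intermediate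
19 | (1R,4S,5S)-4-{(1S,2S)-3-[(tert-butyldiphenylsilyl)oxy]-1-hydroxy-2-methylpropyl}-5-[(1R)-1-(1,3-dithian-2-yl)ethyl]-2-methylcyclohex-2-en-1-yl acetate | CC(=O)O[C@@H]1C[C@H]([C@@H](C)C2SCCCS2)[C@H]([C@H](O)[C@@H](C)CO[Si](c2ccccc2)(c2ccccc2)C(C)(C)C)C=C1C | intermediate
20 | (1R,4S,5S)-4-{(2S)-3-[(tert-butyldiphenylsilyl)oxy]-2-methylpropanoyl}-5-[(1R)-1-(1,3-dithian-2-yl)ethyl]-2-methylcyclohex-2-en-1-yl acetate | CC(=O)O[C@@H]1C[C@H]([C@@H](C)C2SCCCS2)[C@H](C(=O)[C@@H](C)CO[Si](c2ccccc2)(c2ccccc2)C(C)(C)C)C=C1C | intermediate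
21 | (1R,4S,5S)-4-{(3R)-4-[(tert-butyldiphenylsilyl)oxy]-3-methylbut-1-en-2-yl}-5-[(1R)-1-(1,3-dithian-2-yl)ethyl]-2-methylcyclohex-2-en-1-yl acetate | CC(=O)O[C@@H]1C[C@H]([C@@H](C)C2SCCCS2)[C@H](C(=C)[C@@H](C)CO[Si](c2ccccc2)(c2ccccc2)C(C)(C)C)C=C1C | intermediate
22 | (1R,4S,5S)-4-{(3R)-4-[(tert-butyldiphenylsilyl)oxy]-3-methylbut-1-en-2-yl}-2-methyl-5-[(2R)-1-oxopropan-2-yl]cyclohex-2-en-1-yl acetate | CC(=O)O[C@@H]1C[C@H]([C@@H](C)C=O)[C@H](C(=C)[C@@H](C)CO[Si](c2ccccc2)(c2ccccc2)C(C)(C)C)C=C1C | intermediate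
23 | (3S,4R,4aS,6R,8aS)-1-{(E)-1-[(tert-butyldiphenylsilyl)oxy]propan-2-ylidene}-3-hydroxy-4,7-dimethyl-1,2,3,4,4a,5,6,8a-octahydronaphthalen-6-yl acetate | CC(=O)O[C@@H]1C[C@@H]2[C@@H](C)[C@@H](O)C/C(=C(/C)CO[Si](c3ccccc3)(c3ccccc3)C(C)(C)C)[C@@H]2C=C1C | intermediate
24 | (4R,4aS,6R,8aS)-1-{(E)-1-[(tert-butyldiphenylsilyl)oxy]propan-2-ylidene}-4,7-dimethyl-3-oxo-1,2,3,4,4a,5,6,8a-octahydronaphthalen-6-yl acetate | CC(=O)O[C@@H]1C[C@@H]2[C@@H](C)C(=O)C/C(=C(/C)CO[Si](c3ccccc3)(c3ccccc3)C(C)(C)C)[C@@H]2C=C1C | intermediate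
25 | (3R,4R,4aS,6R,8aS)-1-{(E)-1-[(tert-butyldiphenylsilyl)oxy]propan-2-ylidene}-3-hydroxy-4,7-dimethyl-1,2,3,4,4a,5,6,8a-octahydronaphthalen-6-yl acetate | CC(=O)O[C@@H]1C[C@@H]2[C@@H](C)[C@H](O)C/C(=C(/C)CO[Si](c3ccccc3)(c3ccccc3)C(C)(C)C)[C@@H]2C=C1C | intermediate
26 | (3R,4R,4aS,6R,8aS)-1-{(E)-1-[(tert-butyldiphenylsilyl)oxy]propan-2-ylidene}-4,7-dimethyl-1,2,3,4,4a,5,6,8a-octahydronaphthalene-3,6-diyl diacetate | CC(=O)O[C@@H]1C[C@@H]2[C@@H](C)[C@H](OC(C)=O)C/C(=C(/C)CO[Si](c3ccccc3)(c3ccccc3)C(C)(C)C)[C@@H]2C=C1C | intermediate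
27 | (3R,4R,4aS,6R,8aS)-1-[(E)-1-hydroxypropan-2-ylidene]-4,7-dimethyl-1,2,3,4,4a,5,6,8a-octahydronaphthalene-3,6-diyl diacetate | CC(=O)O[C@@H]1C[C@@H]2[C@@H](C)[C@H](OC(C)=O)C/C(=C(/C)CO)[C@@H]2C=C1C | intermediate
28 | (2E)-2-[(3R,4R,4aS,6R,8aS)-3,6-diacetoxy-4,7-dimethyl-3,4,4a,5,6,8a-hexahydronaphthalen-1(2H)-ylidene]propyl formate | CC(=O)O[C@@H]1C[C@@H]2[C@@H](C)[C@H](OC(C)=O)C/C(=C(/C)COC=O)[C@@H]2C=C1C | target

**Step count and risks**

Total step count: 20. Longest linear sequence: 20 steps from 1 (compounds 4, 10 and 14 are bought).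

Steps most likely to fail:

Step 15 (key step). The cyclisation may turn stepwise, so that a tertiary C7 cation loses a proton without control (Z alkene, or loss of the C8 hydrogen to a ring diene), or the aldehyde may attack the ring A alkene instead. The fallback replaces steric rotamer control by a temporary aluminium tether. It sets out from 22: HF·pyridine removes the silyl group to give (1R,4S,5S)-4-[(3R)-4-hydroxy-3-methylbut-1-en-2-yl]-2-methyl-5-[(2R)-1-oxopropan-2-yl]cyclohex-2-en-1-yl acetate F1. With three equivalents of Me2AlCl the first equivalent turns the C13 hydroxyl into a chloro(methyl)aluminium alkoxide, and this aluminium, tied to C13, activates the aldehyde from within the molecule; the C13 arm is then held on the C6 side and the C11 hydrogen is the only one within reach of the carbonyl oxygen. The ene closure should give (3S,4R,4aS,6R,8aS)-3-hydroxy-1-[(E)-1-hydroxypropan-2-ylidene]-4,7-dimethyl-1,2,3,4,4a,5,6,8a-octahydronaphthalen-6-yl acetate F2, and selective silylation of its primary allylic hydroxyl (TBDPSCl, imidazole) comes back to the route at 23.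

Step 8. Regiochemical control may be poor (the acetoxy group steering the acetyl-bearing carbon to the C1 side), the facial pairing of catalyst and C7 centre may be mismatched, or the allylic silyl ether may be lost under the acidic catalyst.

Step 13. Methylenation of the doubly α-branched ketone may be sluggish, with epimerisation at C8 or C11 on long exposure to the Lewis-acidic reagent. The fallback is a two-stage Peterson olefination. It sets out from 20: Me3SiCH2Li with CeCl3 at −78 °C adds to the ketone to give the β-hydroxysilane (1R,4S,5S)-4-{(3S)-4-[(tert-butyldiphenylsilyl)oxy]-2-hydroxy-3-methyl-1-(trimethylsilyl)butan-2-yl}-5-[(1R)-1-(1,3-dithian-2-yl)ethyl]-2-methylcyclohex-2-en-1-yl acetate F3 (either configuration at the new carbinol; the weakly basic cerium reagent should spare the acetate, and any deacetylated material is re-acetylated with Ac2O). Acid-induced elimination with BF3·OEt2 at 0 °C comes back to the route at 21.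

Further compounds
F1 | step 15 | (1R,4S,5S)-4-[(3R)-4-hydroxy-3-methylbut-1-en-2-yl]-2-methyl-5-[(2R)-1-oxopropan-2-yl]cyclohex-2-en-1-yl acetate | CC(=O)O[C@@H]1C[C@H]([C@@H](C)C=O)[C@H](C(=C)[C@@H](C)CO)C=C1C
F2 | step 15 | (3S,4R,4aS,6R,8aS)-3-hydroxy-1-[(E)-1-hydroxypropan-2-ylidene]-4,7-dimethyl-1,2,3,4,4a,5,6,8a-octahydronaphthalen-6-yl acetate | CC(=O)O[C@@H]1C[C@@H]2[C@@H](C)[C@@H](O)C/C(=C(/C)CO)[C@@H]2C=C1C
F3 | step 13 | (1R,4S,5S)-4-{(3S)-4-[(tert-butyldiphenylsilyl)oxy]-2-hydroxy-3-methyl-1-(trimethylsilyl)butan-2-yl}-5-[(1R)-1-(1,3-dithian-2-yl)ethyl]-2-methylcyclohex-2-en-1-yl acetate | CC(=O)O[C@@H]1C[C@H]([C@@H](C)C2SCCCS2)[C@H](C(O)(C[Si](C)(C)C)[C@@H](C)CO[Si](c2ccccc2)(c2ccccc2)C(C)(C)C)C=C1C
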